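**Retrosynthetic overview**

1. The target is the 19‑acetate of andrograpanin. Its four stereocentres (C4, C5, C9, C10) and all twenty skeletal carbons are taken from andrographolide 1; rings A and B and the lactone are bought, not built.
2. The 3,19‑diol of 1 is tied up as cyclic thionocarbonate 2, the only ring formed (step 1). It masks the diol and later serves as the radical leaving group for C3–O (opened in step 3).
3. Key disconnection: the C12–H bond and the C13=C14 butenolide come from C14 allylic diazene 5 by a [1,5]-sigmatropic (retro‑ene) hydrogen shift with loss of N2, reached via 3 and 4 and giving 6.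
4. The C3–O bond is cut by radical fragmentation of the thionocarbonate (7, 8) to andrograpanin 9.
5. Acetylation of the 19‑OH gives target 10.

Assumption: the target is read as 19‑O‑acetylandrograpanin (4R,5S,9R,10S, the andrographolide series, checked centre by centre against the SMILES); andrographolide (labdane) atom numbering is used throughout.

**Route**

Step 1
Reactants: 1 andrographolide
Product: 2 cyclic 3,19-thionocarbonate of andrographolide
Conditions: TCDI (1.05 equiv), THF, 0 → 23 °C
Reagents that add atoms: 1,1'-thiocarbonyldiimidazole, S=C(n1ccnc1)n1ccnc1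
Why: Thiocarbonyl transfer to a 1,3-diol: the primary 19‑OH is thioacylated first and the neighbouring 3‑OH closes the six‑membered 1,3‑dioxane‑2‑thione intramolecularly, faster than the lone secondary allylic 14‑OH reacts with TCDI without DMAP or heat; no stereocentre is touched.

Step 2
Reactants: 2 cyclic 3,19-thionocarbonate of andrographolide
Product: 6 cyclic 3,19-thionocarbonate of 14-deoxyandrographolide, via C14 sulfonylhydrazone adduct 3 (not isolated), via C14 sulfonylhydrazine 4 (not isolated), via C14 allylic diazene 5 (not isolated)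
Conditions: IPNBSH (N-isopropylidene-N'-2-nitrobenzenesulfonylhydrazine), PPh3, DEAD, THF, 0 → 23 °C; then CF3CH2OH/H2O (1:1), 23 °C
Reagents that add atoms: none
Why: Myers–Movassaghi reductive allylic transposition: Mitsunobu SN2 displacement of the only free hydroxyl (C14, inversion), hydrazone hydrolysis and loss of 2‑nitrobenzenesulfinic acid give the monoalkyl diazene, whose [1,5]-sigmatropic (retro‑ene) hydrogen shift expels N2, puts H on C12 and moves the alkene to C13=C14; no stereocentre is created (C14 becomes sp2, C12 becomes CH2).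

Step 3
Reactants: 6 cyclic 3,19-thionocarbonate of 14-deoxyandrographolide
Product: 9 andrograpanin, via S-tributylstannyl thiocarbonate 7 (not isolated), via O-alkyl thiocarbonic acid 8 (not isolated)
Conditions: Bu3SnH (1.3 equiv, slow addition), AIBN (2,2'-azobisisobutyronitrile, cat.), PhMe, 110 °C; then 1 M HCl, THF, 23 °C
Reagents that add atoms: none
Why: Barton–McCombie-type deoxygenation of a cyclic thionocarbonate: Bu3Sn• adds to sulfur and the resulting radical undergoes β‑scission at C3–O (secondary radical) rather than C19–O (primary neopentyl radical); H‑transfer gives C3H2 (no stereocentre), and acid cleaves Sn–S so the thiocarbonic half‑ester loses COS to free the 19‑OH.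

Step 4
Reactants: 9 andrograpanin
Product: 10 andrograpanin 19-acetate (target CNP0350004.2)
Conditions: Ac2O, pyridine, DMAP (4-dimethylaminopyridine, cat.), CH2Cl2, 0 → 23 °C
Reagents that add atoms: acetic anhydride, CC(=O)OC(C)=O
Why: DMAP‑catalysed O‑acylation of the only hydroxyl; the butenolide, the exocyclic alkene and all four stereocentres are inert to these conditions.

**Compound list**

1 | andrographolide, (3E,4S)-3-{2-[(1R,4aS,5R,6R,8aS)-6-hydroxy-5-(hydroxymethyl)-5,8a-dimethyl-2-methylidenedecahydronaphthalen-1-yl]ethylidene}-4-hydroxyoxolan-2-one | C=C1CC[C@@H]2[C@](C)(CO)[C@H](O)CC[C@@]2(C)[C@@H]1C/C=C1/C(=O)OC[C@H]1O | starting material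
2 | cyclic 3,19-thionocarbonate of andrographolide (O3 and O19 joined through C=S as a 1,3-dioxane-2-thione fused at C3–C4; 14S-OH, 12E alkene and 8(17) methylene unchanged) | C=C1CC[C@@H]2[C@]3(C)COC(=S)O[C@@H]3CC[C@@]2(C)[C@@H]1C/C=C1/C(=O)OC[C@H]1O | intermediate
3 | C14 sulfonylhydrazone adduct: 2 with the 14-OH replaced, with inversion (14R), by N(SO2C6H4-2-NO2)–N=CMe2 | C=C1CC[C@@H]2[C@]3(C)COC(=S)O[C@@H]3CC[C@@]2(C)[C@@H]1C/C=C1/C(=O)OC[C@@H]1N(N=C(C)C)S(=O)(=O)c1ccccc1[N+](=O)[O-] | intermediate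
4 | C14 sulfonylhydrazine: as 3 but with N(SO2C6H4-2-NO2)–NH2 at C14 (14R) | C=C1CC[C@@H]2[C@]3(C)COC(=S)O[C@@H]3CC[C@@]2(C)[C@@H]1C/C=C1/C(=O)OC[C@@H]1N(N)S(=O)(=O)c1ccccc1[N+](=O)[O-] | intermediate
5 | C14 allylic diazene: as 3 but with N=NH at C14 (14R), 12E alkene still exocyclic | C=C1CC[C@@H]2[C@]3(C)COC(=S)O[C@@H]3CC[C@@]2(C)[C@@H]1C/C=C1/C(=O)OC[C@@H]1N=N | intermediate
6 | cyclic 3,19-thionocarbonate of 14-deoxyandrographolide (side chain CH2CH2 attached to C3 of a furan-2(5H)-one; 1,3-dioxane-2-thione across O3/O19) | C=C1CC[C@@H]2[C@]3(C)COC(=S)O[C@@H]3CC[C@@]2(C)[C@@H]1CCC1=CCOC1=O | intermediate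
7 | S-tributylstannyl thiocarbonate of andrograpanin (19-O–C(=O)–S–SnBu3, C3 now CH2) | C=C1CC[C@@H]2[C@](C)(COC(=O)S[Sn](CCCC)(CCCC)CCCC)CCC[C@@]2(C)[C@@H]1CCC1=CCOC1=O | intermediate
8 | O-alkyl thiocarbonic acid of andrograpanin (19-O–C(=O)–SH) | C=C1CC[C@@H]2[C@](C)(COC(=O)S)CCC[C@@]2(C)[C@@H]1CCC1=CCOC1=O | intermediate
9 | andrograpanin, 3-{2-[(1R,4aS,5R,8aS)-5-(hydroxymethyl)-5,8a-dimethyl-2-methylidenedecahydronaphthalen-1-yl]ethyl}furan-2(5H)-one | C=C1CC[C@@H]2[C@](C)(CO)CCC[C@@]2(C)[C@@H]1CCC1=CCOC1=O | intermediate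
10 | andrograpanin 19-acetate, [(1R,4aS,5R,8aS)-1,4a-dimethyl-6-methylidene-5-[2-(2-oxo-2,5-dihydrofuran-3-yl)ethyl]decahydronaphthalen-1-yl]methyl acetate | C=C1CC[C@@H]2[C@](C)(COC(C)=O)CCC[C@@]2(C)[C@@H]1CCC1=CCOC1=O | target

**Totals**

Total step count: 4. Longest linear sequence: 4 steps (1 → 2 → 6 → 9 → 10).

**Three steps most likely to fail, with fallbacks**

Step 2 (key step). Risks: the thionocarbonate sulfur may interfere with PPh3/DEAD or the hydrolysis stage; the activated C14 alcohol may undergo 1,4‑elimination to the 11,12‑didehydro butenolide or SN2' capture at C12. The fallback inverts the order so that no thiocarbonyl group is present during the Mitsunobu reaction, while keeping the diazene shift. It sets out from 2 and comes back at 9.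
- Compound 2 is first deoxygenated at C3 (Bu3SnH, AIBN, PhMe, 110 °C; then 1 M HCl). This passes through 3-deoxyandrographolide 19-O-(S-tributylstannyl thiocarbonate) F2 and 3-deoxyandrographolide 19-O-thiocarbonic acid F3 to 3-deoxyandrographolide F4.
- F4 is then treated with IPNBSH, PPh3 and DEAD (2.5 equiv each, THF, 0 → 23 °C), then CF3CH2OH/H2O. The neopentyl primary 19‑OH cannot be displaced and is recovered on aqueous work‑up.
- The C14 alcohol reacts through the 3-deoxy C14 sulfonylhydrazone adduct F5, the 3-deoxy C14 sulfonylhydrazine F6 and the 3-deoxy C14 allylic diazene F7. The retro‑ene loss of N2 from F7 gives andrograpanin 9.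

Step 1. Risks: competing thioacylation of the allylic 14‑OH, double thiocarbonylation, or imidazole‑induced loss of the allylic hydroxyl. The fallback activates only the diol oxygens through a tin acetal. It sets out from 1 and comes back at 2.
- Compound 1 is heated with Bu2SnO (dibutyltin oxide) in MeOH at 65 °C and evaporated to give the 3,19-O-dibutylstannylene acetal of andrographolide F1.
- F1 is treated with thiophosgene (1.0 equiv, CH2Cl2, 0 °C), which closes the thionocarbonate on the two tin‑bound oxygens and gives 2.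

Step 3. Risks: hydrostannylation of the butenolide or the exocyclic alkene at 110 °C, incomplete selectivity between C3–O and C19–O scission, or sluggish Sn–S cleavage. The fallback fixes C19 as the final acetate first and then deoxygenates an acyclic C3 thionocarbonate with a silane, so only one C–O bond can break and no thiocarbonate hydrolysis is needed. It sets out from 6 and comes back at 10, bypassing step 4 as well.
- The thiocarbonyl bridge of 6 is removed with ethylenediamine (THF, 0 °C) to give 14-deoxyandrographolide F8.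
- The primary 19‑OH is acetylated selectively (AcCl, 2,4,6-collidine, CH2Cl2, −78 °C) to 19-O-acetyl-14-deoxyandrographolide F9.
- The hindered 3‑OH is converted with PhOC(S)Cl and DMAP (CH2Cl2, 23 °C) into 19-O-acetyl-3-O-(phenoxythiocarbonyl)-14-deoxyandrographolide F10.
- F10 is reduced with (Me3Si)3SiH and AIBN (PhMe, 80 °C) to give target 10 directly.

**Further compounds**

F1 | step 1 | 3,19-O-dibutylstannylene acetal of andrographolide | C=C1CC[C@@H]2[C@]3(C)CO[Sn](CCCC)(CCCC)O[C@@H]3CC[C@@]2(C)[C@@H]1C/C=C1/C(=O)OC[C@H]1O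
F2 | step 2 | 3-deoxyandrographolide 19-O-(S-tributylstannyl thiocarbonate) | C=C1CC[C@@H]2[C@](C)(COC(=O)S[Sn](CCCC)(CCCC)CCCC)CCC[C@@]2(C)[C@@H]1C/C=C1/C(=O)OC[C@H]1O
F3 | step 2 | 3-deoxyandrographolide 19-O-thiocarbonic acid | C=C1CC[C@@H]2[C@](C)(COC(=O)S)CCC[C@@]2(C)[C@@H]1C/C=C1/C(=O)OC[C@H]1O
F4 | step 2 | 3-deoxyandrographolide | C=C1CC[C@@H]2[C@](C)(CO)CCC[C@@]2(C)[C@@H]1C/C=C1/C(=O)OC[C@H]1O
F5 | step 2 | 3-deoxy C14 sulfonylhydrazone adduct (14R) | C=C1CC[C@@H]2[C@](C)(CO)CCC[C@@]2(C)[C@@H]1C/C=C1/C(=O)OC[C@@H]1N(N=C(C)C)S(=O)(=O)c1ccccc1[N+](=O)[O-]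
F6 | step 2 | 3-deoxy C14 sulfonylhydrazine (14R) | C=C1CC[C@@H]2[C@](C)(CO)CCC[C@@]2(C)[C@@H]1C/C=C1/C(=O)OC[C@@H]1N(N)S(=O)(=O)c1ccccc1[N+](=O)[O-]
F7 | step 2 | 3-deoxy C14 allylic diazene (14R) | C=C1CC[C@@H]2[C@](C)(CO)CCC[C@@]2(C)[C@@H]1C/C=C1/C(=O)OC[C@@H]1N=N
F8 | step 3 | 14-deoxyandrographolide | C=C1CC[C@@H]2[C@](C)(CO)[C@H](O)CC[C@@]2(C)[C@@H]1CCC1=CCOC1=O
F9 | step 3 | 19-O-acetyl-14-deoxyandrographolide | C=C1CC[C@@H]2[C@](C)(COC(C)=O)[C@H](O)CC[C@@]2(C)[C@@H]1CCC1=CCOC1=O
F10 | step 3 | 19-O-acetyl-3-O-(phenoxythiocarbonyl)-14-deoxyandrographolide | C=C1CC[C@@H]2[C@](C)(COC(C)=O)[C@H](OC(=S)Oc3ccccc3)CC[C@@]2(C)[C@@H]1CCC1=CCOC1=O
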